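**Retrosynthetic overview**
1. Target ⇒ chelation-directed 5-O-demethylation of 3-hydroxy-5,6,7,8,4'-pentamethoxyflavone ⇒ C2=C3 epoxidation and isomerisation of 5,6,7,8,4'-pentamethoxyflavone (tangeretin).
2. Tangeretin ⇒ oxidative oxa-Michael closure of ring C from (E)-2'-hydroxy-3',4',5',6',4-pentamethoxychalcone.
3. Chalcone ⇒ key C–C disconnection at Cα=Cβ (the future C3–C2): intermolecular Claisen–Schmidt aldol condensation of 2'-hydroxy-3',4',5',6'-tetramethoxyacetophenone with 4-methoxybenzaldehyde.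
4. Acetophenone ⇒ ortho-acylation of 2,3,4,5-tetramethoxyphenol ⇒ two successive ring oxygenations (Dakin, then ortho-lithiation/borylation/oxidation) starting from 2,3,4-trimethoxybenzaldehyde.
5. Ring order: rings A and B are bought as arenes. Ring C is the only ring made and closes after the aldol step. The 3-OH is then installed and the 5-OH unmasked last.

Assumption: the target SMILES has no stereocentre or stereogenic axis, so the compound is achiral and needs no enantioselective step; the only stereoelement in the route is the E alkene of chalcone 13, which is consumed in step 6.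

**Step 1**
Reactants: 1 2,3,4-trimethoxybenzaldehyde
Product: 3 2,3,4-trimethoxyphenol, via aryl formate 2 (not isolated)
Conditions: 30% aq H2O2 (1.3 equiv), conc. H2SO4 (cat.), MeOH, rt, 12 h
Reagents that add atoms: hydrogen peroxide, OO
Why: In this acid-catalysed Dakin (Baeyer–Villiger type) oxidation the aryl group, activated by its ortho and para methoxy groups, migrates to oxygen to give formate 2, which the acidic methanol cleaves in situ.

**Step 2**
Reactants: 3 2,3,4-trimethoxyphenol
Product: 4 1,2,3,4-tetramethoxybenzene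
Conditions: MeI (1.5 equiv), K2CO3 (2 equiv), acetone, reflux, 8 h, N2
Reagents that add atoms: iodomethane, CI
Why: This is a Williamson ether synthesis (SN2 O-methylation of the phenoxide), and the substrate has only one nucleophilic site.

**Step 3**
Reactants: 4 1,2,3,4-tetramethoxybenzene
Product: 7 2,3,4,5-tetramethoxyphenol, via aryllithium 5 (not isolated), via lithium aryltrimethoxyborate 6 (not isolated)
Conditions: n-BuLi (1.2 equiv), TMEDA (1.2 equiv), THF, 0 °C → rt, 2 h; B(OMe)3 (2 equiv), −78 °C → rt; AcOH (2 equiv), 30% aq H2O2 (2 equiv), 0 °C → rt, 1 h, N2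
Reagents that add atoms: hydrogen peroxide, OO
Why: Directed ortho-metalation, borylation and oxidative 1,2-aryl shift (hydroxydeboronation) give a single phenol because the two ring C–H positions of 4 are equivalent and each lies ortho to a methoxy director.

**Step 4**
Reactants: 7 2,3,4,5-tetramethoxyphenol
Product: 10 1-(2-hydroxy-3,4,5,6-tetramethoxyphenyl)ethan-1-one, via aryl acetate 8 (not isolated), via difluoroboron chelate 9 (not isolated)
Conditions: Ac2O (1.5 equiv), BF3·OEt2 (4 equiv), neat, 0 → 75 °C, 2 h; then H2O–MeOH, 60 °C, 1 h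
Reagents that add atoms: acetic anhydride, CC(=O)OC(C)=O
Why: O-acetylation followed by BF3-mediated Fries rearrangement (Friedel–Crafts C-acylation) can only reach the single free ring position ortho to the phenol oxygen, and the product is held as the six-membered BF2 chelate 9 until hydrolysis.

**Step 5**
Reactants: 10 1-(2-hydroxy-3,4,5,6-tetramethoxyphenyl)ethan-1-one; 11 4-methoxybenzaldehyde
Product: 13 (E)-1-(2-hydroxy-3,4,5,6-tetramethoxyphenyl)-3-(4-methoxyphenyl)prop-2-en-1-one, via aldol adduct 12 (not isolated)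
Conditions: KOH (10 equiv, 50% aq), EtOH, rt, 36 h; then 2 M HCl to pH 3, 0 °C
Reagents that add atoms: none
Why: In this Claisen–Schmidt crossed aldol condensation only 10 can enolise and only 11 offers a non-enolisable aldehyde, so the Cα–Cβ bond forms cleanly between the two fragments, and E1cB dehydration of racemic 12 removes its stereocentre and gives the thermodynamically favoured E enone.

**Step 6**
Reactants: 13 (E)-1-(2-hydroxy-3,4,5,6-tetramethoxyphenyl)-3-(4-methoxyphenyl)prop-2-en-1-one
Product: 16 5,6,7,8,4'-pentamethoxyflavone (tangeretin), via flavanone 14 (not isolated), via 3-iodoflavanone 15 (not isolated)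
Conditions: I2 (0.1 equiv), DMSO, 125 °C, 3 h
Reagents that add atoms: none
Why: In this iodine-catalysed oxidative cyclisation, oxa-Michael addition of the 2'-OH closes ring C, α-iodination and loss of HI give the 4-pyranone (erasing the transient stereocentres), and DMSO reoxidises HI to I2.

**Step 7**
Reactants: 16 5,6,7,8,4'-pentamethoxyflavone
Product: 18 3-hydroxy-5,6,7,8,4'-pentamethoxyflavone, via flavone 2,3-epoxide 17 (not isolated)
Conditions: DMDO (ca. 0.07 M in acetone, 3 equiv), CH2Cl2, 0 °C → rt, 16 h; concentrate; p-TsOH·H2O (0.1 equiv), CH2Cl2, rt, 1 h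
Reagents that add atoms: dimethyldioxirane (DMDO), CC1(C)OO1
Why: Neutral electrophilic epoxidation of the enol-ether-like C2=C3 bond is followed by acid-catalysed opening at the oxygen- and aryl-stabilised C2 and loss of H-3 (epoxide-to-enol isomerisation), and ring A has no C–H bond that could be hydroxylated in competition.

**Step 8**
Reactants: 18 3-hydroxy-5,6,7,8,4'-pentamethoxyflavone
Product: 20 3,5-dihydroxy-6,7,8,4'-tetramethoxyflavone, via bis(dichloroboryl) chelate 19 (not isolated)
Conditions: BCl3 (1.0 M in CH2Cl2, 3 equiv), CH2Cl2, −78 → 0 °C, 2 h; then 1 M aq HCl, rt, 30 min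
Reagents that add atoms: none
Why: In this chelation-directed Lewis-acid ether cleavage the 3-OH is borylated first, then BCl3 held between the C4 carbonyl and the peri 5-OMe activates only that methyl for SN2 attack by chloride, while the unchelated 6-, 7-, 8- and 4'-methyl ethers are inert to BCl3 at or below 0 °C.

**Compound list**
1 | 2,3,4-trimethoxybenzaldehyde | COc1ccc(C=O)c(OC)c1OC | starting material
2 | 2,3,4-trimethoxyphenyl formate (not isolated) | COc1ccc(OC=O)c(OC)c1OC | intermediate
3 | 2,3,4-trimethoxyphenol | COc1ccc(O)c(OC)c1OC | intermediate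
4 | 1,2,3,4-tetramethoxybenzene | COc1ccc(OC)c(OC)c1OC | intermediate
5 | (2,3,4,5-tetramethoxyphenyl)lithium (not isolated) | [Li]c1cc(OC)c(OC)c(OC)c1OC | intermediate
6 | lithium trimethoxy(2,3,4,5-tetramethoxyphenyl)borate (not isolated) | [Li+].CO[B-](OC)(OC)c1cc(OC)c(OC)c(OC)c1OC | intermediate
7 | 2,3,4,5-tetramethoxyphenol | COc1cc(O)c(OC)c(OC)c1OC | intermediate
8 | 2,3,4,5-tetramethoxyphenyl acetate (not isolated) | COc1cc(OC(C)=O)c(OC)c(OC)c1OC | intermediate
9 | difluoroboron chelate of 10 (not isolated) | CC1=[O+][B-](F)(F)Oc2c(OC)c(OC)c(OC)c(OC)c21 | intermediate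
10 | 1-(2-hydroxy-3,4,5,6-tetramethoxyphenyl)ethan-1-one (2'-hydroxy-3',4',5',6'-tetramethoxyacetophenone) | CC(=O)c1c(O)c(OC)c(OC)c(OC)c1OC | intermediate
11 | 4-methoxybenzaldehyde | COc1ccc(C=O)cc1 | starting material
12 | 3-hydroxy-1-(2-hydroxy-3,4,5,6-tetramethoxyphenyl)-3-(4-methoxyphenyl)propan-1-one (racemic, not isolated) | COc1ccc(C(O)CC(=O)c2c(O)c(OC)c(OC)c(OC)c2OC)cc1 | intermediate
13 | (E)-1-(2-hydroxy-3,4,5,6-tetramethoxyphenyl)-3-(4-methoxyphenyl)prop-2-en-1-one | COc1ccc(/C=C/C(=O)c2c(O)c(OC)c(OC)c(OC)c2OC)cc1 | intermediate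
14 | 5,6,7,8,4'-pentamethoxyflavanone (racemic, not isolated) | COc1ccc(C2CC(=O)c3c(OC)c(OC)c(OC)c(OC)c3O2)cc1 | intermediate
15 | 3-iodo-5,6,7,8,4'-pentamethoxyflavanone (racemic, not isolated) | COc1ccc(C2Oc3c(OC)c(OC)c(OC)c(OC)c3C(=O)C2I)cc1 | intermediate
16 | 5,6,7,8,4'-pentamethoxyflavone (tangeretin) | COc1ccc(-c2cc(=O)c3c(OC)c(OC)c(OC)c(OC)c3o2)cc1 | intermediate
17 | 2,3-epoxy-5,6,7,8,4'-pentamethoxyflavanone (racemic, not isolated) | COc1ccc(cc1)C12OC1C(=O)c1c(OC)c(OC)c(OC)c(OC)c1O2 | intermediate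
18 | 3-hydroxy-5,6,7,8,4'-pentamethoxyflavone | COc1ccc(-c2oc3c(OC)c(OC)c(OC)c(OC)c3c(=O)c2O)cc1 | intermediate
19 | 3,5-bis(dichloroboryloxy)-6,7,8,4'-tetramethoxyflavone, both borons chelated to the C4 carbonyl (not isolated) | COc1ccc(-c2oc3c(OC)c(OC)c(OC)c(OB(Cl)Cl)c3c(=O)c2OB(Cl)Cl)cc1 | intermediate
20 | 3,5-dihydroxy-6,7,8,4'-tetramethoxyflavone (achiral) | COc1ccc(-c2oc3c(OC)c(OC)c(OC)c(O)c3c(=O)c2O)cc1 | target

**Total step count:** 8. **Longest linear sequence:** 8 steps (1 → 20). Compound 11 is purchased and enters at step 5.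

**Three steps most likely to fail**

Step 3. The lithiation may stall, or the very electron-rich phenol 7 may be over-oxidised by H2O2 to a methoxyquinone. The fallback sets out from 4 and comes back at 7. It replaces the carbanion chemistry with electrophilic formylation and a peracid oxidation that keeps the phenol masked. Vilsmeier–Haack formylation of 4 (POCl3, DMF, 80 °C, then water) gives 2,3,4,5-tetramethoxybenzaldehyde F1. Baeyer–Villiger oxidation with mCPBA in CH2Cl2 gives 2,3,4,5-tetramethoxyphenyl formate F2. Once the peracid has been washed out, methanolysis with catalytic K2CO3 in MeOH under N2 releases 7.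

Step 7. DMDO may convert the electron-poor pyranone alkene only partly, or it may attack the anisyl ring. Direct alkaline peroxide oxidation of chalcone 13 is not a safe substitute, because 6'-methoxychalcones tend to give aurones. The fallback sets out from 16 and comes back at 18, and it reverses the polarity at C3. Deprotonation with LiN(iPr)2 in THF at −78 °C gives 3-lithio-5,6,7,8,4'-pentamethoxyflavone F3. B(OMe)3 traps it as lithium trimethoxy(5,6,7,8,4'-pentamethoxyflavon-3-yl)borate F4. AcOH and 30% H2O2 at 0 °C then oxidise the C–B bond to give 18.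

Step 8. The 3-O-boron chelate may tie up the carbonyl so that the 5-OMe reacts sluggishly, and forcing the reaction risks loss of the 6-OMe. The fallback sets out from 16 and comes back at 20. It exchanges the 5-methyl for a benzyl group before the 3-OH exists, so the last step is a hydrogenolysis rather than a Lewis-acid cleavage.
- BCl3 in CH2Cl2 at −78 → 0 °C converts 16 into 5-(dichloroboryloxy)-6,7,8,4'-tetramethoxyflavone F5. Aqueous HCl hydrolyses this to 5-hydroxy-6,7,8,4'-tetramethoxyflavone F6.
- BnBr and K2CO3 in DMF at 80 °C give 5-benzyloxy-6,7,8,4'-tetramethoxyflavone F7.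
- DMDO in CH2Cl2–acetone gives 5-benzyloxy-2,3-epoxy-6,7,8,4'-tetramethoxyflavanone F8. Catalytic p-TsOH·H2O isomerises this to 5-benzyloxy-3-hydroxy-6,7,8,4'-tetramethoxyflavone F9.
- H2 (1 atm) over 10% Pd/C in EtOAc–MeOH at rt removes the benzyl group to give 20.

**Further compounds**
F1 | step 3 | 2,3,4,5-tetramethoxybenzaldehyde | COc1cc(C=O)c(OC)c(OC)c1OC
F2 | step 3 | 2,3,4,5-tetramethoxyphenyl formate | COc1cc(OC=O)c(OC)c(OC)c1OC
F3 | step 7 | 3-lithio-5,6,7,8,4'-pentamethoxyflavone | COc1ccc(-c2oc3c(OC)c(OC)c(OC)c(OC)c3c(=O)c2[Li])cc1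
F4 | step 7 | lithium trimethoxy(5,6,7,8,4'-pentamethoxyflavon-3-yl)borate | [Li+].COc1ccc(-c2oc3c(OC)c(OC)c(OC)c(OC)c3c(=O)c2[B-](OC)(OC)OC)cc1
F5 | step 8 | 5-(dichloroboryloxy)-6,7,8,4'-tetramethoxyflavone | COc1ccc(-c2cc(=O)c3c(OB(Cl)Cl)c(OC)c(OC)c(OC)c3o2)cc1
F6 | step 8 | 5-hydroxy-6,7,8,4'-tetramethoxyflavone | COc1ccc(-c2cc(=O)c3c(O)c(OC)c(OC)c(OC)c3o2)cc1
F7 | step 8 | 5-benzyloxy-6,7,8,4'-tetramethoxyflavone | COc1ccc(-c2cc(=O)c3c(OCc4ccccc4)c(OC)c(OC)c(OC)c3o2)cc1
F8 | step 8 | 5-benzyloxy-2,3-epoxy-6,7,8,4'-tetramethoxyflavanone (racemic) | COc1ccc(cc1)C12OC1C(=O)c1c(OCc3ccccc3)c(OC)c(OC)c(OC)c1O2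
F9 | step 8 | 5-benzyloxy-3-hydroxy-6,7,8,4'-tetramethoxyflavone | COc1ccc(-c2oc3c(OC)c(OC)c(OC)c(OCc4ccccc4)c3c(=O)c2O)cc1
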